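If you take over this flask from me, it holds the racemate with 0.2 mol% of free catalyst, gas held at 9.5 mM, and the impurity, charged in a smaller amount than the catalyst. I treat it as the limiting reagent of a poisoning, one catalyst per impurity.

in all of them: left-handed substrate 0.20 M; right-handed substrate 0.20 M; gas 9.5 mM (held)
- Tuesday's: free catalyst 0.28 mol%; impurity 0.17 mM; run made earlier
- Friday's: free catalyst 0.44 mol%; impurity 0.17 mM; run made earlier
- Thursday's: free catalyst 0.2 mol%; impurity 0.085 mM; run made earlier
- flask: free catalyst 0.2 mol%; impurity 0.17 mM; time 8.0 min

| run | time / min | right-handed substrate / % | left-handed substrate / % |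
|---|---|---|---|
| Tuesday's | 0.417 | 49.7 | 33.0 |
| Tuesday's | 0.667 | 49.4 | 26.5 |
| Tuesday's | 0.833 | 48.3 | 21.5 |
| Tuesday's | 1.33 | 47.9 | 14.1 |
| Tuesday's | 2.00 | 46.7 | 7.2 |
| Tuesday's | 3.00 | 46.4 | 4.2 |
| Tuesday's | 5.00 | 44.0 | 1.0 |
| Friday's | 0.417 | 49.3 | 29.8 |
| Friday's | 0.667 | 48.7 | 21.2 |
| Friday's | 0.833 | 48.6 | 17.2 |
| Friday's | 1.33 | 48.3 | 9.1 |
| Friday's | 2.00 | 45.9 | 3.6 |
| Friday's | 3.00 | 44.8 | 1.6 |
| Friday's | 5.00 | 43.0 | 0.3 |
| Thursday's | 0.417 | 49.4 | 35.0 |
| Thursday's | 0.667 | 48.8 | 28.0 |
| Thursday's | 1.33 | 48.1 | 15.9 |
| Thursday's | 2.50 | 47.0 | 7.0 |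
| Thursday's | 5.00 | 45.0 | 1.5 |

(scatter of a reading: 0.5 percentage points)

- free catalyst is single-handed; left-handed substrate and right-handed substrate are mirror images of each other, charged as a racemate, each of them at the stated concentration
- what was read earlier has a scatter of 0.5 percentage points, one standard deviation
- at the start none of the gas is in solution

- whether the excess of right-handed substrate over left-handed substrate among what is left of the two reaches 80% by 8.0 min (yes / no)
- the highest excess of right-handed substrate over left-handed substrate among what is left of the two up to 8.0 min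

Leave the gas held, since I read my rates from runs at 9.5 mM. What I carry is the poisoned share, impurity charged over catalyst charged:42.5% here, and on Thursday's, with the same loading,

21.2%

Between 0.417 min and 1.33 min, Friday's left-handed substrate falls faster than Tuesday's by a reading of

1.40

and the root of their unpoisoned loadings gives

1.35

So I take the rate as that root, and this flask's clock runs slower than Thursday's by

1.17

Thursday's reads an excess of 93.5% at 5.00 min, higher than the 80% wanted, and my clock, an estimate from early rates, carries that time to 5.85 min, before 8.0 min. I commit to yes, with a top of about 93.5%.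

The forecast says yes, with a top of 96.5% (92% to 99%), holding that “Each impurity appears to kill about one catalyst equivalent”. The flask gives yes and 95.6%.

    reagent + free catalyst + right-handed substrate → free catalyst + right-handed product (k = 386 M⁻² s⁻¹)
    free catalyst + impurity → spent catalyst B (k = 88900 M⁻¹ s⁻¹)
    2 free catalyst → spent catalyst A (k = 18.4 M⁻¹ s⁻¹)
    gas ⇌ reagent, rate k4*(csat - [reagent]) (kL = 0.568 s⁻¹)
    reagent + free catalyst + left-handed substrate → free catalyst + left-handed product (k = 11000 M⁻² s⁻¹)

By 0.800 min this flask's impurity stands at 0% and spent catalyst B at 42.5% of the catalyst charged, against my 42.5%, while left-handed substrate is at 27.8%, where Thursday's read 28.0% at 0.667 min, which my clock carries to 0.781 min. After that spent catalyst B stays put while free catalyst falls to 11.4% at 8.00 min, pairing off into spent catalyst A at 46.1%, and the flask ends with left-handed substrate at 0.977% beside right-handed substrate at 43.6%.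

(The earlier runs and the new flask are simulated for an exercise, noise included.)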